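## Analysis of the target

Isocryptomerin consists of two flavone (2-aryl-4H-chromen-4-one) units. One is a 5-hydroxy-7-methoxy-4'-hydroxyflavone and the other an apigenin skeleton; a diaryl ether runs from C6 of ring A of the methoxyflavone to C4' of ring B of the apigenin unit. The molecule is flat and achiral, with no stereocentre, so every problem of the synthesis is one of regiochemistry. The sensitive groups are four free phenols (two chelated 5-OH groups, one 7-OH, one 4'-OH), which oxidise readily as phenoxides in air. There is also a single methyl ether at C7 that must survive while every other oxygen ends free, and two pyranones that open in hot alkali. The hard bond is C6–O: it sits on a hexasubstituted ring between the chelated 5-OH and the 7-OMe, and C6 is not where a 5-hydroxy-7-methoxyflavone is oxidised, because the position para to the 5-OH is C8. The strategy rests on the 5-OH of the methoxyflavone unit, which is ortho to C4a just as O1 is. Once the O1–C2 bond of that pyranone opens, ring A carries two hydroxyls ortho to the acyl group, and reclosure through the former O5 renumbers the ring so that C8 becomes C6. An ether installed at the accessible C8 position can therefore be moved to C6 in the last step. The apigenin unit has the same 5-OH, but its ring A is symmetric about the C4a–C7 axis, so the same process changes nothing there.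

## Retrosynthetic reasoning

**16 to 14 (through 15).** The last disconnection is the pyranone of the methoxyflavone unit, not the diaryl ether. Cutting O1–C2 of 16 gives the open-chain diketone 15, whose two hydroxyls ortho to the acyl group differ only in their neighbours (aryloxy on one side, C–H on the other). Closing 15 through the other hydroxyl gives 14, the isomer with the ether at C8. This cut is preferred to the C6–O bond because a direct C6–O coupling would have to be made at a doubly flanked position that no simple oxidation reaches. Forward, 14 has to open, reclose on the former 5-oxygen and settle on the side of 16 without loss of the methyl ether.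

**14 to 13.** Three O–benzyl bonds are cut. The benzyl ethers keep the 4'-, 5- and 7-oxygens silent through the base-mediated steps. Forward, they must come off without reduction of either C2=C3 bond, and before the acid step, so that no benzyl cation is released next to electron-rich phloroglucinol rings.

**13 to 11 (through 12).** The O1–C2 bond of the apigenin pyranone and its C2=C3 unsaturation are removed, which gives the 2'-hydroxychalcone 11. This places the second flavone on a standard oxidative cyclisation whose only requirement is a free ortho hydroxyl.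

**11 to 8 and 10.** The chalcone Cα=Cβ bond is cut (aldol condensation). This divides the molecule into a methoxyflavone carrying a benzaldehyde (8) and a protected phloroacetophenone (10). Forward, the condensation has to proceed without opening the pyranone already present in 8.

**10 to 9.** Two O–benzyl bonds are cut; the third hydroxyl of 9 is chelated to the acetyl group and stays free for the later ring closure.

**8 to 6 and 7.** The diaryl ether is cut on the benzaldehyde side, between C4 of 7 and O8 of 6. On this side the bond can be made by nucleophilic aromatic substitution with the phenoxide as nucleophile, so the crowded electron-rich ring A never has to act as electrophile. Forward, the 8-OH must react and the chelated 5-OH must not.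

**6 to 4 (through 5).** The C8–O bond is cut. An Elbs oxidation puts oxygen para to the only free phenol of 4, which is exactly C8.

**4 to 3 to 1 and 2.** The O1–C2 bond is cut (cyclodehydration), then the acyl–CH2 bond (C-acylation of the acetophenone polyanion). Ring A of 3 is symmetric, so the closure has no regiochemical choice. The 7-OMe is present in 1 from the start and remains the only methyl ether in the whole route.

## Alternatives that were turned down

**Alternative 1: aryne insertion for the apigenin pyranone.**
- Disconnection: the apigenin pyranone is cut at C4–C4a and O1–C8a. Its ring A comes from 3,5-bis(benzyloxy)benzyne A2, and everything else from the arylpropiolic acid A1, which already contains the complete 6-aryloxy methoxyflavone.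
- Forward key step: the carboxylate of A1 adds to A2, the aryl anion attacks the acyl carbon (net insertion into the acyl C–O bond), and the resulting o-hydroxyaryl ynone closes by 6-endo-dig oxa-Michael addition to the protected biflavone A3.
- For it: the conditions are nearly neutral, one flask forms two ring bonds and closes the ring, and the benzyloxy group next to the aryne bond directs the oxygen nucleophile to the remote carbon, which gives the 5,7-pattern. It avoids strong hydroxide next to a finished flavone and is stronger on that point than step 6 of the chosen route.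
- Against it: the key step is spent on the easy half. A1 must already hold the C6–O ether on the hexasubstituted ring, so the real problem is only moved into the preparation of A1 (6-oxygenation, then O-arylation at a position flanked on both sides). A1 also needs an alkynoic acid built onto the diaryl ether and is prone to decarboxylation, A2 needs a purpose-made precursor, and the end game must cleave the 5-OMe of A3 while keeping the 7-OMe.
- Comparison: it is several steps longer, and its risk is spread over the insertion and an unsolved ether formation. The chosen route forms the ether at the position that is easy to oxygenate and confines the risk to one final step that uses only aqueous acid.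

**Alternative 2: two-directional double Baker–Venkataraman transfer.**
- Disconnection: both flavones are cut at C2–C3 back to the bis(aryl ester) A4, built on a diaryl ether that carries one acetophenone and one benzoate.
- Forward key step: strong base converts A4 into the bis(1,3-diketone) A5 by two intramolecular acyl transfers, each through a six-membered transition state. A separate acid step then closes both pyranones.
- For it: it is convergent and treats both units in the same operations. The ether position is fixed from the start, because oxidation para to the chelated hydroxyl at the acetophenone stage lands on the carbon that becomes C6, and the second ortho oxygen is capped as a methyl ether so closure can go only one way. On regiochemical certainty it is stronger than the chosen route, which depends on the position of an equilibrium.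
- Against it: A4 carries two aryl esters and two enolisable ketones, and both transfers must succeed against ester cleavage. Its assembly needs two selective esterifications and an ether formation on an acetophenone that is itself aldol-active. The capping methyl ether at C5 must be removed at the end without touching the 7-OMe, which adds a chelation-controlled demethylation to the debenzylation.
- Comparison: the step count is about the same. The chosen route offers a single methyl ether throughout, so no late differentiation is needed. Each pyranone is made on a substrate with one reactive site, and the arylation uses the only unchelated hydroxyl.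

**Alternative 3: benzannulation of ring A.**
- Disconnection: ring A of the methoxyflavone is cut at C8–C8a and C4a–C5 into the aryloxy siloxydiene A6 and the sulfinylpyranone A7.
- Forward key step: the nucleophilic CH2 terminus of A6 adds to C2 of A7 and the ketene-acetal carbon to C3. Loss of the sulfinyl group as a sulfenic acid and of the silyl methyl ether aromatises the adduct to A8, with the 5-OH, 6-aryloxy and 7-OMe groups in place.
- For it: the hexasubstituted ring is made with its substitution pattern dictated by the polarity of the diene, the ether is at C6 from the start, and no equilibrium is involved. On that point it is as strong as Alternative 2.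
- Against it: A6 is a tetra-heteroatom-substituted diene that is sensitive to hydrolysis and must be prepared and used at once. The C2=C3 bond of a 4-pyranone such as A7 is a reluctant dienophile even with the sulfinyl activator. A8 is still only a bromophenyl ether, so the whole apigenin unit (formylation, chalcone, cyclisation, deprotection) has yet to be built.
- Comparison: it is clearly longer, and it constructs a ring A that can be bought as a phloroacetophenone. The chosen route uses intact commercial ring A units for both flavones.

Key step: step 9

Assumption: compounds 1 and 2 are taken as catalogue materials, and the 6-aryloxy/8-aryloxy equilibrium is assumed to follow the preference known for simpler 5-hydroxy-7,8-dioxygenated flavones.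

## Route

**Step 1**
Reactants: 1 1-(2,6-dihydroxy-4-methoxyphenyl)ethanone; 2 4-(benzyloxy)benzoyl chloride
Product: 3 1-[4-(benzyloxy)phenyl]-3-(2,6-dihydroxy-4-methoxyphenyl)propane-1,3-dione
Conditions: LiN(SiMe3)2 (4.2 equiv), THF, −78 °C → rt; aq. HCl work-up
Reagents that add atoms: none
Why: Claisen-type C-acylation of a lithium polyanion; three equivalents of amide base give the bis(phenoxide) enolate, which is acylated on carbon because the chelated lithium phenoxides are poor nucleophiles, and the fourth equivalent deprotonates the diketone so that it is not acylated again.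

**Step 2**
Reactants: 3 1-[4-(benzyloxy)phenyl]-3-(2,6-dihydroxy-4-methoxyphenyl)propane-1,3-dione
Product: 4 2-[4-(benzyloxy)phenyl]-5-hydroxy-7-methoxy-4H-chromen-4-one (genkwanin 4'-benzyl ether)
Conditions: H2SO4 (cat.), AcOH, 90 °C
Reagents that add atoms: none
Why: Acid-catalysed cyclodehydration of an o-hydroxyaryl 1,3-diketone, the closing stage of the Baker–Venkataraman flavone synthesis; the two ortho hydroxyls of 3 are equivalent, so only one flavone can form, and the benzyl ether, on a ring deactivated by the pyranone, should tolerate the short exposure to dilute acid.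

**Step 3**
Reactants: 4 2-[4-(benzyloxy)phenyl]-5-hydroxy-7-methoxy-4H-chromen-4-one
Product: 6 2-[4-(benzyloxy)phenyl]-5,8-dihydroxy-7-methoxy-4H-chromen-4-one, via potassium flavon-8-yl sulfate 5 (not isolated)
Conditions: K2S2O8, aq. KOH, pyridine, 0 °C → rt; then aq. HCl, 90 °C
Reagents that add atoms: potassium peroxodisulfate, [K+].[K+].[O-]S(=O)(=O)OOS(=O)(=O)[O-]
Why: Elbs persulfate oxidation; the 5-phenoxide attacks the peroxide oxygen through its para carbon C8 to give aryl sulfate 5, which aqueous acid hydrolyses at sulfur. The 5-OH is the only free phenol, so ring B stays out of the reaction, and unreacted 4 should be recoverable before the hydrolysis.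

**Step 4**
Reactants: 6 2-[4-(benzyloxy)phenyl]-5,8-dihydroxy-7-methoxy-4H-chromen-4-one; 7 4-fluorobenzaldehyde
Product: 8 4-({2-[4-(benzyloxy)phenyl]-5-hydroxy-7-methoxy-4-oxo-4H-chromen-8-yl}oxy)benzaldehyde
Conditions: K2CO3 (1.1 equiv), DMF (degassed), 90 °C, Ar
Reagents that add atoms: none
Why: Nucleophilic aromatic substitution (addition–elimination) on the para-formyl-activated aryl fluoride; only the 8-phenoxide forms and reacts, because the 5-OH is held in a hydrogen bond to the C4 carbonyl and is less acidic and less nucleophilic, the same bias that allows monoalkylation of 5,8-dihydroxyflavones at O8. Air is excluded because the hydroquinone monoanion is easily oxidised.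

**Step 5**
Reactants: 9 1-(2,4,6-trihydroxyphenyl)ethanone
Product: 10 1-[2,4-bis(benzyloxy)-6-hydroxyphenyl]ethanone
Conditions: BnBr (2.05 equiv), K2CO3, acetone, reflux
Reagents that add atoms: benzyl bromide, BrCc1ccccc1
Why: Williamson etherification; the para hydroxyl and one ortho hydroxyl are alkylated, after which the remaining ortho hydroxyl is chelated to the acetyl group and resists a third alkylation.

**Step 6**
Reactants: 8 4-({2-[4-(benzyloxy)phenyl]-5-hydroxy-7-methoxy-4-oxo-4H-chromen-8-yl}oxy)benzaldehyde; 10 1-[2,4-bis(benzyloxy)-6-hydroxyphenyl]ethanone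
Product: 11 (E)-1-[2,4-bis(benzyloxy)-6-hydroxyphenyl]-3-[4-({2-[4-(benzyloxy)phenyl]-5-hydroxy-7-methoxy-4-oxo-4H-chromen-8-yl}oxy)phenyl]prop-2-en-1-one
Conditions: KOH, EtOH/THF, 0 °C → rt
Reagents that add atoms: none
Why: Claisen–Schmidt condensation (crossed aldol with E1cB dehydration) between a non-enolisable aldehyde and the acetophenone enolate, giving the conjugated E-alkene. The flavone already present is carried as its 5-phenoxide, a vinylogous carboxylate that lowers the electrophilicity of C2 towards hydroxide.

**Step 7**
Reactants: 11 the (E)-chalcone of step 6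
Product: 13 2-[4-(benzyloxy)phenyl]-8-{4-[5,7-bis(benzyloxy)-4-oxo-4H-chromen-2-yl]phenoxy}-5-hydroxy-7-methoxy-4H-chromen-4-one, via flavanone 12 (not isolated)
Conditions: I2 (10 mol%), DMSO, 120 °C
Reagents that add atoms: none
Why: Iodine-catalysed oxidative cyclisation of a 2'-hydroxychalcone; oxa-Michael closure gives flavanone 12, α-iodination and loss of HI give the flavone, and DMSO reoxidises HI to iodine. The benzyl ethers, the diaryl ether and the existing flavone are spectators.

**Step 8**
Reactants: 13 the tribenzyl ether of the 8-O-linked biflavone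
Product: 14 8-[4-(5,7-dihydroxy-4-oxo-4H-chromen-2-yl)phenoxy]-5-hydroxy-2-(4-hydroxyphenyl)-7-methoxy-4H-chromen-4-one (8-O-linked isomer of isocryptomerin)
Conditions: H2 (1 atm), Pd/C (10%), THF/MeOH, rt
Reagents that add atoms: none
Why: Hydrogenolysis of three benzyl aryl ethers; the C2=C3 bonds are vinylogous esters conjugated to aryl groups and should not be reduced at atmospheric pressure and room temperature, and the methyl and diaryl ethers are inert.

**Step 9**
Reactants: 14 the 8-O-linked isomer of isocryptomerin
Product: 16 isocryptomerin, via open-chain 1,3-diketone 15 (not isolated)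
Conditions: 3 M aq. H2SO4/1,4-dioxane (1:1), 100 °C, sealed tube, Ar
Reagents that add atoms: none
Why: Wessely–Moser rearrangement. Protonation of the C4 carbonyl makes C2 of the methoxyflavone unit electrophilic; water adds there and the hemiketal opens at O1–C2 to the 1,3-diketone 15, whose ring A now has two free hydroxyls ortho to the acyl group. Rotation about the aryl–carbonyl bond lets the former 5-OH add to the C2 ketone in a 6-exo-trig hemiketalisation, and loss of water re-forms the pyranone, now with the former C6–H carbon as C8 and the aryloxy carbon as C6; no stereocentre is formed. The closest known reaction type is the acid isomerisation of 8-substituted 5-hydroxyflavones (hydroxy, alkoxy, C-glycosyl) into their 6-substituted isomers. The apigenin unit opens and recloses in the same way, but its ring A is symmetric about the acyl axis, so that process is degenerate. The selectivity needed is thermodynamic, the 6-aryloxy over the 8-aryloxy isomer, and it is expected from the general preference of 5-hydroxyflavones for the 5,6,7- over the 5,7,8-oxygenation pattern. Chemoselectivity rests on the acid: aqueous H2SO4 has no nucleophilic counter-ion, so the C7 methyl ether and the diaryl ether should survive where HI or HBr would demethylate.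

## Compound list

1 | 1-(2,6-dihydroxy-4-methoxyphenyl)ethanone | CC(=O)c1c(O)cc(OC)cc1O | starting material
2 | 4-(benzyloxy)benzoyl chloride | O=C(Cl)c1ccc(OCc2ccccc2)cc1 | starting material
3 | 1-[4-(benzyloxy)phenyl]-3-(2,6-dihydroxy-4-methoxyphenyl)propane-1,3-dione | COc1cc(O)c(C(=O)CC(=O)c2ccc(OCc3ccccc3)cc2)c(O)c1 | intermediate
4 | 2-[4-(benzyloxy)phenyl]-5-hydroxy-7-methoxy-4H-chromen-4-one (genkwanin 4'-benzyl ether) | COc1cc(O)c2c(=O)cc(-c3ccc(OCc4ccccc4)cc3)oc2c1 | intermediate
5 | potassium 2-[4-(benzyloxy)phenyl]-5-hydroxy-7-methoxy-4-oxo-4H-chromen-8-yl sulfate | COc1cc(O)c2c(=O)cc(-c3ccc(OCc4ccccc4)cc3)oc2c1OS(=O)(=O)[O-].[K+] | intermediate (not isolated)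
6 | 2-[4-(benzyloxy)phenyl]-5,8-dihydroxy-7-methoxy-4H-chromen-4-one | COc1cc(O)c2c(=O)cc(-c3ccc(OCc4ccccc4)cc3)oc2c1O | intermediate
7 | 4-fluorobenzaldehyde | O=Cc1ccc(F)cc1 | starting material
8 | 4-({2-[4-(benzyloxy)phenyl]-5-hydroxy-7-methoxy-4-oxo-4H-chromen-8-yl}oxy)benzaldehyde | COc1cc(O)c2c(=O)cc(-c3ccc(OCc4ccccc4)cc3)oc2c1Oc1ccc(C=O)cc1 | intermediate
9 | 1-(2,4,6-trihydroxyphenyl)ethanone | CC(=O)c1c(O)cc(O)cc1O | starting material
10 | 1-[2,4-bis(benzyloxy)-6-hydroxyphenyl]ethanone | CC(=O)c1c(O)cc(OCc2ccccc2)cc1OCc1ccccc1 | intermediate
11 | (E)-1-[2,4-bis(benzyloxy)-6-hydroxyphenyl]-3-[4-({2-[4-(benzyloxy)phenyl]-5-hydroxy-7-methoxy-4-oxo-4H-chromen-8-yl}oxy)phenyl]prop-2-en-1-one | COc1cc(O)c2c(=O)cc(-c3ccc(OCc4ccccc4)cc3)oc2c1Oc1ccc(/C=C/C(=O)c2c(O)cc(OCc3ccccc3)cc2OCc2ccccc2)cc1 | intermediate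
12 | 2-[4-(benzyloxy)phenyl]-8-{4-[5,7-bis(benzyloxy)-4-oxochroman-2-yl]phenoxy}-5-hydroxy-7-methoxy-4H-chromen-4-one (racemic flavanone) | COc1cc(O)c2c(=O)cc(-c3ccc(OCc4ccccc4)cc3)oc2c1Oc1ccc(C2CC(=O)c3c(OCc4ccccc4)cc(OCc4ccccc4)cc3O2)cc1 | intermediate (not isolated)
13 | 2-[4-(benzyloxy)phenyl]-8-{4-[5,7-bis(benzyloxy)-4-oxo-4H-chromen-2-yl]phenoxy}-5-hydroxy-7-methoxy-4H-chromen-4-one | COc1cc(O)c2c(=O)cc(-c3ccc(OCc4ccccc4)cc3)oc2c1Oc1ccc(-c2cc(=O)c3c(OCc4ccccc4)cc(OCc4ccccc4)cc3o2)cc1 | intermediate
14 | 8-[4-(5,7-dihydroxy-4-oxo-4H-chromen-2-yl)phenoxy]-5-hydroxy-2-(4-hydroxyphenyl)-7-methoxy-4H-chromen-4-one | COc1cc(O)c2c(=O)cc(-c3ccc(O)cc3)oc2c1Oc1ccc(-c2cc(=O)c3c(O)cc(O)cc3o2)cc1 | intermediate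
15 | 1-{3-[4-(5,7-dihydroxy-4-oxo-4H-chromen-2-yl)phenoxy]-2,6-dihydroxy-4-methoxyphenyl}-3-(4-hydroxyphenyl)propane-1,3-dione | COc1cc(O)c(C(=O)CC(=O)c2ccc(O)cc2)c(O)c1Oc1ccc(-c2cc(=O)c3c(O)cc(O)cc3o2)cc1 | intermediate (not isolated)
16 | isocryptomerin, 6-[4-(5,7-dihydroxy-4-oxo-4H-chromen-2-yl)phenoxy]-5-hydroxy-2-(4-hydroxyphenyl)-7-methoxy-4H-chromen-4-one | COc1cc2oc(-c3ccc(O)cc3)cc(=O)c2c(O)c1Oc1ccc(-c2cc(=O)c3c(O)cc(O)cc3o2)cc1 | target

## Step count and risk

Total step count: 9. Longest linear sequence: 8 steps (steps 1, 2, 3, 4, 6, 7, 8, 9); step 5 is a one-step side branch.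

**Step 9 (key step).**
- Risk: equilibration may stop at a mixture, because an aryloxy group at C6 versus C8 may differ less in energy than the hydroxy and methoxy cases on which the preference is established. Prolonged heating may also slowly hydrolyse the aryloxy group from the ring-opened acylphloroglucinol.
- Fallback: replace thermodynamic control by a kinetically controlled reclosure at the benzyl-protected stage. Setting out from 13, warming with KOH in aqueous pyridine should open both pyranones to the bis(1,3-diketone) F1. Brief treatment with catalytic H2SO4 in dry AcOH at moderate temperature should then close both rings irreversibly. On the methoxy ring the hydroxyl next to C–H should react faster than the one flanked by the aryloxy group, which would give the 6-O-linked tribenzyl ether F2. The apigenin diketone has only one free ortho hydroxyl and can only return to its flavone. Hydrogenolysis of F2 (H2, Pd/C) rejoins the route at 16.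

**Step 3.**
- Risk: Elbs oxidations commonly stall at partial conversion, and sulfate radicals can over-oxidise the electron-rich phenoxide to quinonoid and coupled material.
- Fallback: a two-electron oxidation through the quinone. Setting out from 4, PhI(OCOCF3)2 (trivalent iodine, two equivalents) in aqueous MeCN at 0 °C should deliver water para to the iodine-bound phenol oxygen and give 2-[4-(benzyloxy)phenyl]-7-methoxy-4H-chromene-4,5,8-trione F3. Reduction with Na2S2O4 in a two-phase system returns to the route at 6.

**Step 4.**
- Risk: the 8-phenoxide is flanked by O1 and the 7-OMe, so substitution may be slow at a temperature where the hydroquinone monoanion is oxidised or the 5-OH begins to be arylated.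
- Fallback: a copper-catalysed Ullmann etherification in place of the uncatalysed substitution. Setting out from 6, coupling with 4-bromobenzaldehyde (CuI, picolinic acid, K3PO4, DMSO, 80 °C, Ar), a ligand system suited to hindered phenols, leads directly to 8 without a new intermediate.

**Step 6.**
- Risk: hydroxide may add to C2 of the pyranone already present and open it, followed by retro-Claisen cleavage, in competition with a slow condensation of the dianion of 10.
- Fallback: build the second diketone by acylation, so that no hydroxide is present. Setting out from 8, Pinnick oxidation (NaClO2, NaH2PO4, 2-methylbut-2-ene, tBuOH/H2O) gives 4-({2-[4-(benzyloxy)phenyl]-5-hydroxy-7-methoxy-4-oxo-4H-chromen-8-yl}oxy)benzoic acid F4. Oxalyl chloride with catalytic DMF converts it into the acid chloride F5. Adding F5 to the lithium polyanion of 10 (LiN(SiMe3)2, THF, −78 °C), the same C-acylation as in step 1, gives the 1,3-diketone F6. Cyclodehydration as in step 2 (cat. H2SO4, AcOH) rejoins the route at 13, bypassing steps 6 and 7.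

## Further compounds

F1 | step 9 | 1-[4-(benzyloxy)phenyl]-3-[3-(4-{3-[2,4-bis(benzyloxy)-6-hydroxyphenyl]-3-oxopropanoyl}phenoxy)-2,6-dihydroxy-4-methoxyphenyl]propane-1,3-dione | COc1cc(O)c(C(=O)CC(=O)c2ccc(OCc3ccccc3)cc2)c(O)c1Oc1ccc(C(=O)CC(=O)c2c(O)cc(OCc3ccccc3)cc2OCc2ccccc2)cc1
F2 | step 9 | 2-[4-(benzyloxy)phenyl]-6-{4-[5,7-bis(benzyloxy)-4-oxo-4H-chromen-2-yl]phenoxy}-5-hydroxy-7-methoxy-4H-chromen-4-one | COc1cc2oc(-c3ccc(OCc4ccccc4)cc3)cc(=O)c2c(O)c1Oc1ccc(-c2cc(=O)c3c(OCc4ccccc4)cc(OCc4ccccc4)cc3o2)cc1
F3 | step 3 | 2-[4-(benzyloxy)phenyl]-7-methoxy-4H-chromene-4,5,8-trione | COC1=CC(=O)C2=C(OC(=CC2=O)c2ccc(OCc3ccccc3)cc2)C1=O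
F0 | step 4 | none | none
F4 | step 6 | 4-({2-[4-(benzyloxy)phenyl]-5-hydroxy-7-methoxy-4-oxo-4H-chromen-8-yl}oxy)benzoic acid | COc1cc(O)c2c(=O)cc(-c3ccc(OCc4ccccc4)cc3)oc2c1Oc1ccc(C(=O)O)cc1
F5 | step 6 | 4-({2-[4-(benzyloxy)phenyl]-5-hydroxy-7-methoxy-4-oxo-4H-chromen-8-yl}oxy)benzoyl chloride | COc1cc(O)c2c(=O)cc(-c3ccc(OCc4ccccc4)cc3)oc2c1Oc1ccc(C(=O)Cl)cc1
F6 | step 6 | 1-[2,4-bis(benzyloxy)-6-hydroxyphenyl]-3-[4-({2-[4-(benzyloxy)phenyl]-5-hydroxy-7-methoxy-4-oxo-4H-chromen-8-yl}oxy)phenyl]propane-1,3-dione | COc1cc(O)c2c(=O)cc(-c3ccc(OCc4ccccc4)cc3)oc2c1Oc1ccc(C(=O)CC(=O)c2c(O)cc(OCc3ccccc3)cc2OCc2ccccc2)cc1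
A1 | alternative 1 | 3-[4-({2-[4-(benzyloxy)phenyl]-5,7-dimethoxy-4-oxo-4H-chromen-6-yl}oxy)phenyl]prop-2-ynoic acid | COc1cc2oc(-c3ccc(OCc4ccccc4)cc3)cc(=O)c2c(OC)c1Oc1ccc(C#CC(=O)O)cc1
A2 | alternative 1 | 3,5-bis(benzyloxy)benzyne | C1#CC(OCc2ccccc2)=CC(OCc2ccccc2)=C1
A3 | alternative 1 | 2-[4-(benzyloxy)phenyl]-6-{4-[5,7-bis(benzyloxy)-4-oxo-4H-chromen-2-yl]phenoxy}-5,7-dimethoxy-4H-chromen-4-one | COc1cc2oc(-c3ccc(OCc4ccccc4)cc3)cc(=O)c2c(OC)c1Oc1ccc(-c2cc(=O)c3c(OCc4ccccc4)cc(OCc4ccccc4)cc3o2)cc1
A4 | alternative 2 | 2-acetyl-3,5-bis(benzyloxy)phenyl 4-(3-acetyl-4-{[4-(benzyloxy)benzoyl]oxy}-2,6-dimethoxyphenoxy)benzoate | CC(=O)c1c(OC(=O)c2ccc(OCc3ccccc3)cc2)cc(OC)c(Oc2ccc(C(=O)Oc3cc(OCc4ccccc4)cc(OCc4ccccc4)c3C(C)=O)cc2)c1OC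
A5 | alternative 2 | 1-[4-(benzyloxy)phenyl]-3-[3-(4-{3-[2,4-bis(benzyloxy)-6-hydroxyphenyl]-3-oxopropanoyl}phenoxy)-6-hydroxy-2,4-dimethoxyphenyl]propane-1,3-dione | O=C(CC(=O)c1ccc(OCc2ccccc2)cc1)c1c(O)cc(OC)c(Oc2ccc(C(=O)CC(=O)c3c(O)cc(OCc4ccccc4)cc3OCc3ccccc3)cc2)c1OC
A6 | alternative 3 | 2-(4-bromophenoxy)-1,3-dimethoxy-1-(trimethylsilyloxy)buta-1,3-diene | C=C(OC)C(Oc1ccc(Br)cc1)=C(OC)O[Si](C)(C)C
A7 | alternative 3 | 6-[4-(benzyloxy)phenyl]-3-(phenylsulfinyl)-4H-pyran-4-one (racemic at sulfur) | O=c1cc(-c2ccc(OCc3ccccc3)cc2)occ1S(=O)c1ccccc1
A8 | alternative 3 | 2-[4-(benzyloxy)phenyl]-6-(4-bromophenoxy)-5-hydroxy-7-methoxy-4H-chromen-4-one | COc1cc2oc(-c3ccc(OCc4ccccc4)cc3)cc(=O)c2c(O)c1Oc1ccc(Br)cc1
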